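All constants belong to no real substance; the flask was simulated.

An easy step comes first here: target goes to over-reaction product by one first-order step that does not return, so reckon the fraction of target left, not the fraction made.

| setting | Wednesday's | Tuesday's |
|---|---|---|
| starting material | 0.50 M | 0.50 M |
| remark | one stirred flow tank at steady state, fed with the mixture as stated, mean residence time 80 s | a closed flask charged with all of it at once and left for 80 s |
| time |  | 80 s |

    intermediate B → intermediate C (k1 = 0.149 s⁻¹)
    target → over-reaction product (k2 = 0.0471 s⁻¹)
    intermediate C ⇌ intermediate D (K3 = 2.7, k3 = 0.0198 s⁻¹)
    starting material → intermediate A (k4 = 0.0717 s⁻¹)
    intermediate A → intermediate B (k5 = 0.277 s⁻¹)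
    intermediate C → target (k6 = 1.09 s⁻¹)
    intermediate D → side product (k7 = 0.0346 s⁻¹)

- the set-up with the highest share of target in all that became target or side product or over-reaction product, at the outlet or at the end ("none" if the first two lie within 2 percentage points) (Wednesday's / Tuesday's / none)
- share of target in all that became target or side product or over-reaction product, at the outlet or at the end, Wednesday's
- share of target in all that became target or side product or over-reaction product, at the outlet or at the end, Tuesday's

- the stated concentrations are those of everything mixed, before any reaction; amounts are the same in each set-up
- run time (Tuesday's): 80 s

Multiply 0.0471 s⁻¹ by the 80 s that both set-ups give and you get 3.77, the exposure: the over-reaction constant times the holding time, a Damköhler number. The bench rule says that target made at once and held in a closed flask keeps a fraction of one over e to the exposure, here 2.31 %.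

Wednesday's tank is simpler. At steady state over-reaction product leaves as fast as it forms, so its outlet amount is the exposure times that of target, whatever feeds target. Of those two, target is then one over one plus the exposure, 21.0 %. At intermediate C, the step to target runs 55.1 times the forward step to intermediate D, so side product should pull Wednesday's share a little under that.

The closed-flask rule has a border, and Tuesday's lies beyond it: the starting step is 1.52 times the over-reaction constant, so target is still being made while earlier target is lost. Since 0.0471 s⁻¹ is below each step of the chain to target, each of those steps multiplies the late amount by its constant over its constant minus the over-reaction constant. Together they give 5.37, and so 12.4 % of the charge as target. I take that as a high figure for Tuesday's, since the term that carries the starting step's own decay subtracts from it and at 80 s still comes to 2.62 % of the charge, and I still pick the tank.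

The forecast named Wednesday's, with 20.7 % against 9.8 %, since “the contest is mainly how long target sits exposed to over-reaction”.

The simulation gives 20.7 % for Wednesday's and 9.77 % for Tuesday's, so Wednesday's is best; the tank stands just under my 21.0 %, and the target in Tuesday's flask stands under my high 12.4 % of the charge. In Tuesday's flask at 80.0 s, with 0.0471 s⁻¹ against 0.0717 s⁻¹ for the starting step, starting material is down to 0.323 %, target stands at 9.66 % and over-reaction product at 87.9 %. Read at 150 s, Tuesday's flask has an exposure of 7.07, for which the same factor gives 0.459 %, and it holds 0.441 % target.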